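The earlier runs and the new flask were computed with constants of no real substance.

I wanted the target at the end of each flask. Target appears as starting material goes, so I first asked which number the answer hangs on.

| flask | starting material | first nucleophile | second nucleophile | temperature | remark | time |
|---|---|---|---|---|---|---|
| midnight | 0.010 M | 0.020 M | 0.010 M | 70 °C | run made earlier |  |
| autumn | 0.010 M | 0.020 M | 0.040 M | 92 °C | run made earlier |  |
| dusk | 0.010 M | 0.040 M | 0.020 M | 70 °C | run made earlier |  |
| gamma | 0.010 M | 0.0200 M | 0.0200 M | 80 °C |  | 5.0 h |
| alpha | 0.010 M | 0.0200 M | 0.0200 M | 100 °C |  | 5.0 h |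
| delta | 0.010 M | 0.0200 M | 0.0200 M | 60 °C |  | 5.0 h |

midnight run (percent of the starting material charged)

| time / h | starting material / % | intermediate / % | other capture product / % | target / % | side product / % |
|---|---|---|---|---|---|
| 1.00 | 83.6 | 1.7 | 2.4 | 12.6 | 0.1 |
| 2.00 | 69.4 | 1.9 | 2.6 | 24.8 | 1.2 |
| 3.00 | 57.4 | 1.0 | 3.0 | 35.1 | 2.1 |
| 4.00 | 47.2 | 1.7 | 2.7 | 44.1 | 4.3 |

autumn run (percent of the starting material charged)

| time / min | starting material / % | intermediate / % | other capture product / % | target / % | side product / % |
|---|---|---|---|---|---|
| 20.0 | 60.7 | 4.0 | 8.3 | 25.3 | 0.9 |
| 40.0 | 35.9 | 3.7 | 8.9 | 48.5 | 4.2 |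
| 60.0 | 21.0 | 3.4 | 8.7 | 60.8 | 7.2 |
| 80.0 | 11.6 | 2.3 | 8.6 | 68.3 | 9.2 |

dusk run (percent of the starting material charged)

| time / h | starting material / % | intermediate / % | other capture product / % | target / % | side product / % |
|---|---|---|---|---|---|
| 0.500 | 91.2 | 1.1 | 1.5 | 6.0 | 0.2 |
| 1.33 | 79.1 | 0.8 | 2.5 | 17.2 | 0.5 |
| 2.50 | 63.2 | 1.0 | 3.1 | 31.7 | 0.9 |
| 4.00 | 48.0 | 0.8 | 3.3 | 46.2 | 2.3 |

(scatter of a reading: 0.3 percentage points)

- in percentages every species weighs as the starting material in it: one side product counts as two
- what was read earlier has a scatter of 0.3 percentage points, one standard deviation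
- a reading or a percentage of target counts all its forms, free or not

* which of these there is most of at the end, counted by the starting material in it, gamma (other capture product / target / starting material / side product / intermediate)
* which of these there is most of at the end, counted by the starting material in it, alpha (other capture product / target / starting material / side product / intermediate)
* which of these there is most of at the end, counted by the starting material in it, delta (other capture product / target / starting material / side product / intermediate)
* final amount of the leader among these, as a percentage of the starting material charged, in gamma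
* final amount of the leader among these, as a percentage of the starting material charged, in alpha
* final amount of the leader among these, as a percentage of the starting material charged, in delta

I took the numbers in turn. The other capture product read 2.7 % at the last midnight reading and 8.6 % at the last autumn reading, far less than the target in each , so I did not need it closely. The side product reached 9.2 % in the autumn run and was still climbing. I had its trend from two temperatures, so alpha carries that doubt. The intermediate read 1.7 % at the last midnight reading, so I took its formation from starting material as the rate-limiting step. That decay has a constant k, and the lives elapsed are n, the time over its time constant. The fraction left is exp(−n). One percent of error in k moves that fraction by n·exp(−n) points, which peaks at one life and fades after many. So k had to be good for delta and gamma, and alpha forgave it.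

Then the number itself. Dusk had twice the nucleophile charges of midnight, yet the two kept 48.0 % and 47.2 % at 4.00 h. Together they gave k = 0.186 h⁻¹ at 70 °C. Autumn gave 1.62 h⁻¹ at 92 °C, which means an activation energy of 102 kJ mol⁻¹. My count of lives elapsed was 0.316 for delta, 2.57 for gamma and 16.7 for alpha. So I expected 72.9 % of the starting material left in delta and 7.65 % in gamma. One percent of error in k was worth 0.23 percentage points in delta and far less in alpha.

The forecast held that “starting material decays first order and does not depend on either nucleophile”. It gave target in gamma at 75 % (68 % to 81 %), target in alpha at 72 % (62 % to 81 %), and starting material in delta at 72.5 % (70.5 % to 74.5 %).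

The flasks gave target in gamma at 73.5 %, target in alpha at 82.1 %, and starting material in delta at 72.7 %. Gamma and delta fell inside the forecast's ranges. Alpha stood 10 points above its figure, with side product at 12.9 % against its 25.

    second nucleophile + intermediate → other capture product (k = 0.0485 M⁻¹ s⁻¹, Ea = 76.0 kJ mol⁻¹)
    first nucleophile + intermediate → target (k = 0.0710 M⁻¹ s⁻¹, Ea = 53.0 kJ mol⁻¹)
    first nucleophile + target ⇌ idle adduct, settled at all times (K = 640 M⁻¹, ΔH = −17.0 kJ mol⁻¹)
    starting material → intermediate (k = 1.74 × 10⁻⁵ s⁻¹, Ea = 100 kJ mol⁻¹)
    starting material + target → side product (k = 0.00382 M⁻¹ s⁻¹, Ea = 74.0 kJ mol⁻¹)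
    second nucleophile → decomposed reagent (k = 1.50 × 10⁻⁴ s⁻¹, Ea = 109 kJ mol⁻¹)
    (constants at 60 °C)

The main reason alpha ended with 82.1 % of target was its temperature. With that difference taken away, the flask held 20.5 %. By my count alpha had 16.7 lives against 0.316 in delta. Delta's count leaves 72.9 %, and delta kept 72.7 %. For the flask like gamma at 65 °C I counted 0.546 lives, which leaves 57.9 %, and it ended with 57.6 % of starting material and 33.4 % of target.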